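**Strategy.** The route rests on closing the cyclohexene ring (C1 = CH stereocentre, C2 = methyl-bearing alkene carbon, C3 = alkene CH, C6 = CMe2) at the bond between C1 and vinylic C2; C1 is wedged between quaternary C6 and the C2=C3 alkene. The precursor is an acyclic alkenyl boronate with boron cis to the tether (future C2=C3), linked to an (E)-vinyl 2-pyridyl sulfone (future C1 and its exocyclic CH2). Rh/chiraphos-catalysed intramolecular conjugate addition forms C1–C2, sets (S)-C1 and fixes the alkene position in one operation. The sulfonyl group then serves as the carbanion handle that joins this C10 ring fragment to a C10 bromide from geranyl acetate; desulfonylation and esterification with α-linolenic acid finish.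

Key step: step 5

Assumption: methyl 4,4-dimethyl-5-oxopentanoate (1) is taken as a catalogue compound.

**Step 1**
Reactants: 1 methyl 4,4-dimethyl-5-oxopentanoate; 2 2-(methylsulfonyl)pyridine
Product: 4 methyl (5E)-4,4-dimethyl-6-(pyridin-2-ylsulfonyl)hex-5-enoate, via lithiated sulfonylmethylphosphonate 3 (not isolated)
Conditions: 2, LiN(SiMe3)2 (2.1 equiv), THF, −78 °C; ClP(O)(OEt)2; then 1, −78 °C to rt
Reagents that add atoms: none
Why: One-pot Horner–Wadsworth–Emmons olefination: the methyl sulfone is phosphorylated and deprotonated in the flask, and the stabilised anion should add to the non-enolisable neopentyl aldehyde and eliminate to the (E)-vinyl sulfone without touching the ester.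

**Step 2**
Reactants: 4 methyl (5E)-4,4-dimethyl-6-(pyridin-2-ylsulfonyl)hex-5-enoate
Product: 5 (5E)-4,4-dimethyl-6-(pyridin-2-ylsulfonyl)hex-5-enal
Conditions: i-Bu2AlH (1.1 equiv), CH2Cl2, −78 °C; MeOH quench, aqueous tartrate work-up
Reagents that add atoms: none
Why: Partial reduction of the methyl ester through the aluminium hemiacetal that is stable at −78 °C, with the electron-poor vinyl sulfone expected to be inert to the electrophilic hydride at this temperature.

**Step 3**
Reactants: 5 (5E)-4,4-dimethyl-6-(pyridin-2-ylsulfonyl)hex-5-enal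
Product: 6 2-{[(1E,6Z)-7-iodo-3,3-dimethylocta-1,6-dien-1-yl]sulfonyl}pyridine (iodine cis to the chain CH2, methyl trans)
Conditions: [Ph3PEt]I, n-BuLi, THF, rt; I2, −78 °C; NaN(SiMe3)2, −20 °C; then 5, −78 °C
Reagents that add atoms: ethyltriphenylphosphonium iodide CC[P+](c1ccccc1)(c1ccccc1)c1ccccc1.[I-]; iodine II
Why: Stork–Zhao-type Wittig olefination with the non-stabilised α-iodo ylide, whose kinetic cis-oxaphosphetane should deliver the (Z)-2-iodoalkene, while the hindered β-carbon of the vinyl sulfone is not expected to compete with the aldehyde.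

**Step 4**
Reactants: 6 2-{[(1E,6Z)-7-iodo-3,3-dimethylocta-1,6-dien-1-yl]sulfonyl}pyridine
Product: 7 2-{[(1E,6E)-3,3-dimethyl-7-(4,4,5,5-tetramethyl-1,3,2-dioxaborolan-2-yl)octa-1,6-dien-1-yl]sulfonyl}pyridine (boron cis to the chain CH2, methyl trans; the 6E descriptor follows from C > B)
Conditions: B2pin2, PdCl2(PPh3)2 (3 mol %), PPh3, KOPh, toluene, 50 °C
Reagents that add atoms: bis(pinacolato)diboron CC1(C)OB(OC1(C)C)B1OC(C)(C)C(C)(C)O1
Why: Miyaura borylation of an alkenyl iodide, which proceeds with retention of alkene geometry through oxidative addition, phenoxide-assisted transmetalation with the diboron and reductive elimination.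

**Step 5**
Reactants: 7 2-{[(1E,6E)-3,3-dimethyl-7-(4,4,5,5-tetramethyl-1,3,2-dioxaborolan-2-yl)octa-1,6-dien-1-yl]sulfonyl}pyridine
Product: 8 2-({[(1S)-2,6,6-trimethylcyclohex-2-en-1-yl]methyl}sulfonyl)pyridine
Conditions: Rh(acac)(C2H4)2 (5 mol %), (S,S)-chiraphos (5.5 mol %), KOH (20 mol %), dioxane/H2O 10:1, 80 °C
Reagents that add atoms: none
Why: Hydroxide-assisted transmetalation of the alkenyl–B(pin) to monovalent rhodium gives an alkenylrhodium with the metal cis to the tether, syn-insertion of the sulfonyl alkene into Rh–C forms the C2–C1 bond, and water protonates the N,C-chelated α-sulfonyl alkylrhodium and regenerates Rh–OH. The closest known reaction type is the Rh/chiraphos-catalysed enantioselective conjugate addition of alkenylboron reagents to β-substituted α,β-unsaturated 2-pyridyl sulfones (Hayashi–Miyaura type), here run intramolecularly. The cyclohexene closes in the 6-exo-trig mode, with the preformed C2=C3 alkene inside the ring and the sulfonyl-bearing carbon outside. The stereocentre C1 is set by the chiral diphosphine on rhodium, which must deliver C2 to the Re face of the β-carbon (priorities CH–SO2 > CMe2 > H) to give (S); the (S,S)-ligand is proposed, and its mirror image is equally available should the sense of induction be the opposite. The step needs insertion to outrun protodeboronation and the alkylrhodium to be protonated instead of undergoing β-hydride elimination; the six-membered intramolecular geometry and chelation by the pyridine nitrogen should secure both. Because the alkene enters with fixed geometry and never passes through a cation or allyl species, no isomer with a C1=C2 or exocyclic double bond should form.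

**Step 6**
Reactants: 9 geranyl acetate, (2E)-3,7-dimethylocta-2,6-dien-1-yl acetate
Product: 10 (2E,6E)-8-hydroxy-3,7-dimethylocta-2,6-dien-1-yl acetate
Conditions: SeO2 (0.3 equiv), t-BuOOH (3 equiv), salicylic acid (cat.), CH2Cl2, rt
Reagents that add atoms: tert-butyl hydroperoxide CC(C)(C)OO
Why: Catalytic SeO2 allylic oxidation (ene reaction, then [2,3]-sigmatropic shift), which should select the (E)-methyl group of the electron-richer terminal alkene and give the (E)-allylic alcohol.

**Step 7**
Reactants: 10 (2E,6E)-8-hydroxy-3,7-dimethylocta-2,6-dien-1-yl acetate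
Product: 11 (2E,6E)-8-bromo-3,7-dimethylocta-2,6-dien-1-yl acetate
Conditions: CBr4, PPh3, CH2Cl2, 0 °C
Reagents that add atoms: carbon tetrabromide BrC(Br)(Br)Br
Why: Appel bromination by SN2 displacement at the primary allylic carbon, which should proceed without allylic transposition or loss of alkene geometry and leave the acetate intact.

**Step 8**
Reactants: 8 2-({[(1S)-2,6,6-trimethylcyclohex-2-en-1-yl]methyl}sulfonyl)pyridine; 11 (2E,6E)-8-bromo-3,7-dimethylocta-2,6-dien-1-yl acetate
Product: 12 (2E,6E)-3,7-dimethyl-9-(pyridin-2-ylsulfonyl)-9-[(1S)-2,6,6-trimethylcyclohex-2-en-1-yl]nona-2,6-dien-1-yl acetate (mixture of epimers at the sulfonyl-bearing carbon, which is removed in step 9)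
Conditions: 8, LiN(i-Pr)2 (1.0 equiv), THF, −78 °C; then 11, −78 to −40 °C
Reagents that add atoms: none
Why: Alkylation of the α-sulfonyl carbanion by SN2 attack on the primary allylic bromide, which should be faster than attack on the acetate at low temperature and does not touch the non-acidic ring stereocentre.

**Step 9**
Reactants: 12 (2E,6E)-3,7-dimethyl-9-(pyridin-2-ylsulfonyl)-9-[(1S)-2,6,6-trimethylcyclohex-2-en-1-yl]nona-2,6-dien-1-yl acetate
Product: 14 (2E,6E)-3,7-dimethyl-9-[(1S)-2,6,6-trimethylcyclohex-2-en-1-yl]nona-2,6-dien-1-ol, via acetate 13 (not isolated)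
Conditions: Na/Hg (6% Na), Na2HPO4, MeOH/THF, −20 °C to rt; then K2CO3, MeOH, rt
Reagents that add atoms: none
Why: Single-electron reductive desulfonylation cleaves the C–S bond of the easily reduced pyridyl sulfone and replaces it by C–H, and base-catalysed methanolysis then removes the acetate, with the isolated alkenes and the stereocentre expected to be unaffected.

**Step 10**
Reactants: 14 (2E,6E)-3,7-dimethyl-9-[(1S)-2,6,6-trimethylcyclohex-2-en-1-yl]nona-2,6-dien-1-ol; 15 α-linolenic acid, (9Z,12Z,15Z)-octadeca-9,12,15-trienoic acid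
Product: 16 (2E,6E)-3,7-dimethyl-9-[(1S)-2,6,6-trimethylcyclohex-2-en-1-yl]nona-2,6-dien-1-yl (9Z,12Z,15Z)-octadeca-9,12,15-trienoate
Conditions: EDC·HCl, DMAP (0.2 equiv), CH2Cl2, 0 °C to rt, argon, dark
Reagents that add atoms: none
Why: Steglich-type carbodiimide esterification through the acyl-pyridinium intermediate, mild enough that neither the skipped (Z,Z,Z)-triene nor the allylic ester should isomerise.

**Compound list**

1 | methyl 4,4-dimethyl-5-oxopentanoate | COC(=O)CCC(C)(C)C=O | starting material
2 | 2-(methylsulfonyl)pyridine | CS(=O)(=O)c1ccccn1 | starting material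
3 | diethyl [(pyridin-2-ylsulfonyl)methyl]phosphonate (present as its lithio derivative) | CCOP(=O)(CS(=O)(=O)c1ccccn1)OCC | intermediate
4 | methyl (5E)-4,4-dimethyl-6-(pyridin-2-ylsulfonyl)hex-5-enoate | COC(=O)CCC(C)(C)/C=C/S(=O)(=O)c1ccccn1 | intermediate
5 | (5E)-4,4-dimethyl-6-(pyridin-2-ylsulfonyl)hex-5-enal | O=CCCC(C)(C)/C=C/S(=O)(=O)c1ccccn1 | intermediate
6 | 2-{[(1E,6Z)-7-iodo-3,3-dimethylocta-1,6-dien-1-yl]sulfonyl}pyridine | C/C(I)=C/CCC(C)(C)/C=C/S(=O)(=O)c1ccccn1 | intermediate
7 | 2-{[(1E,6E)-3,3-dimethyl-7-(4,4,5,5-tetramethyl-1,3,2-dioxaborolan-2-yl)octa-1,6-dien-1-yl]sulfonyl}pyridine | C/C(B1OC(C)(C)C(C)(C)O1)=C/CCC(C)(C)/C=C/S(=O)(=O)c1ccccn1 | intermediate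
8 | 2-({[(1S)-2,6,6-trimethylcyclohex-2-en-1-yl]methyl}sulfonyl)pyridine | O=S(=O)(C[C@@H]1C(C)=CCCC1(C)C)c1ccccn1 | intermediate
9 | geranyl acetate | CC(=O)OC/C=C(\C)CCC=C(C)C | starting material
10 | (2E,6E)-8-hydroxy-3,7-dimethylocta-2,6-dien-1-yl acetate | CC(=O)OC/C=C(\C)CC/C=C(\C)CO | intermediate
11 | (2E,6E)-8-bromo-3,7-dimethylocta-2,6-dien-1-yl acetate | CC(=O)OC/C=C(\C)CC/C=C(\C)CBr | intermediate
12 | (2E,6E)-3,7-dimethyl-9-(pyridin-2-ylsulfonyl)-9-[(1S)-2,6,6-trimethylcyclohex-2-en-1-yl]nona-2,6-dien-1-yl acetate | CC(=O)OC/C=C(\C)CC/C=C(\C)CC([C@@H]1C(C)=CCCC1(C)C)S(=O)(=O)c1ccccn1 | intermediate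
13 | (2E,6E)-3,7-dimethyl-9-[(1S)-2,6,6-trimethylcyclohex-2-en-1-yl]nona-2,6-dien-1-yl acetate | CC(=O)OC/C=C(\C)CC/C=C(\C)CC[C@@H]1C(C)=CCCC1(C)C | intermediate
14 | (2E,6E)-3,7-dimethyl-9-[(1S)-2,6,6-trimethylcyclohex-2-en-1-yl]nona-2,6-dien-1-ol | OC/C=C(\C)CC/C=C(\C)CC[C@@H]1C(C)=CCCC1(C)C | intermediate
15 | α-linolenic acid | CC/C=C\C/C=C\C/C=C\CCCCCCCC(=O)O | starting material
16 | (2E,6E)-3,7-dimethyl-9-[(1S)-2,6,6-trimethylcyclohex-2-en-1-yl]nona-2,6-dien-1-yl (9Z,12Z,15Z)-octadeca-9,12,15-trienoate | CC/C=C\C/C=C\C/C=C\CCCCCCCC(=O)OC/C=C(\C)CC/C=C(\C)CC[C@@H]1C(C)=CCCC1(C)C | target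

**Step count and risks**

Total steps: 10. Longest linear sequence: 8 steps (steps 1, 2, 3, 4, 5, 8, 9, 10).

Steps most likely to fail:

Step 5. Insertion at the β-carbon next to the quaternary centre may be slow, so that protodeboronation of the alkenylrhodium overtakes ring closure, or the catalyst may discriminate the two faces of the acceptor poorly. The fallback sets out from 6 and omits the boronate. Iodine–lithium exchange (t-BuLi, 2 equiv, THF, −78 °C) should trigger an anionic 6-exo-trig addition of the alkenyllithium to the vinyl sulfone. Protonation (NH4Cl) would give racemic 2-{[(2,6,6-trimethylcyclohex-2-en-1-yl)methyl]sulfonyl}pyridine F1. Preparative chromatography on a chiral stationary phase would separate the enantiomers, and the (S)-enantiomer comes back to the route at 8.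

Step 4. The alkenylpalladium formed by oxidative addition may insert the tethered sulfonyl alkene (intramolecular Heck cyclisation) before it transmetalates with the diboron. The fallback sets out from 1 and installs boron before the acceptor exists.
- Acetalisation (HC(OMe)3, TsOH, MeOH) should give methyl 5,5-dimethoxy-4,4-dimethylpentanoate F2.
- i-Bu2AlH at −78 °C should give 5,5-dimethoxy-4,4-dimethylpentanal F3.
- The iodo-ylide olefination of step 3 should give (2Z)-2-iodo-7,7-dimethoxy-6,6-dimethylhept-2-ene F4.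
- t-BuLi, then 2-isopropoxy-4,4,5,5-tetramethyl-1,3,2-dioxaborolane, should give with retention 2-[(2E)-7,7-dimethoxy-6,6-dimethylhept-2-en-2-yl]-4,4,5,5-tetramethyl-1,3,2-dioxaborolane F5, with no palladium involved.
- Mild aqueous acid should unmask (5E)-2,2-dimethyl-6-(4,4,5,5-tetramethyl-1,3,2-dioxaborolan-2-yl)hept-5-enal F6.
- Horner–Wadsworth–Emmons olefination with 3, as in step 1, comes back to the route at 7.

Step 3. The α-iodo ylide may decompose, give eroded Z selectivity, or add to the vinyl sulfone. The fallback sets out from 5. Dibromo-olefination (CBr4, PPh3, CH2Cl2, 0 °C) should give 2-{[(1E)-7,7-dibromo-3,3-dimethylhepta-1,6-dien-1-yl]sulfonyl}pyridine F7. Palladium-catalysed Negishi monomethylation selective for the bromine trans to the chain (MeZnCl, PdCl2(DPEphos), THF) should then give 2-{[(1E,6Z)-7-bromo-3,3-dimethylocta-1,6-dien-1-yl]sulfonyl}pyridine F8. The oxidative addition that is favoured here places palladium trans to the tether, where it cannot reach the acceptor. Miyaura borylation of this bromide under the conditions of step 4 comes back to the route at 7.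

**Further compounds**

F1 | step 5 | racemic 2-{[(2,6,6-trimethylcyclohex-2-en-1-yl)methyl]sulfonyl}pyridine | O=S(=O)(CC1C(C)=CCCC1(C)C)c1ccccn1
F2 | step 4 | methyl 5,5-dimethoxy-4,4-dimethylpentanoate | COC(=O)CCC(C)(C)C(OC)OC
F3 | step 4 | 5,5-dimethoxy-4,4-dimethylpentanal | O=CCCC(C)(C)C(OC)OC
F4 | step 4 | (2Z)-2-iodo-7,7-dimethoxy-6,6-dimethylhept-2-ene | C/C(I)=C/CCC(C)(C)C(OC)OC
F5 | step 4 | 2-[(2E)-7,7-dimethoxy-6,6-dimethylhept-2-en-2-yl]-4,4,5,5-tetramethyl-1,3,2-dioxaborolane | C/C(B1OC(C)(C)C(C)(C)O1)=C/CCC(C)(C)C(OC)OC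
F6 | step 4 | (5E)-2,2-dimethyl-6-(4,4,5,5-tetramethyl-1,3,2-dioxaborolan-2-yl)hept-5-enal | C/C(B1OC(C)(C)C(C)(C)O1)=C/CCC(C)(C)C=O
F7 | step 3 | 2-{[(1E)-7,7-dibromo-3,3-dimethylhepta-1,6-dien-1-yl]sulfonyl}pyridine | BrC(Br)=CCCC(C)(C)/C=C/S(=O)(=O)c1ccccn1
F8 | step 3 | 2-{[(1E,6Z)-7-bromo-3,3-dimethylocta-1,6-dien-1-yl]sulfonyl}pyridine | C/C(Br)=C/CCC(C)(C)/C=C/S(=O)(=O)c1ccccn1
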